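The runs are calculated from invented constants.

The mol% of free catalyst is the unit I reckon in here: I want to know what each one buys in target while the substrate can also go elsewhere.

| flask | substrate | free catalyst | remark | time |
|---|---|---|---|---|
| north-west | 0.050 M | 5.8 mol% | run made earlier |  |
| west | 0.050 M | 16 mol% | run made earlier |  |
| north-east | 0.050 M | 22 mol% | run made earlier |  |
| beta | 0.050 M | 8 mol% |  | 8.0 min |
| zeta | 0.050 M | 15 mol% |  | 8.0 min |
| theta | 0.050 M | 30 mol% |  | 8.0 min |

| run | time / min | target / % | substrate / % |
|---|---|---|---|
| north-west | 0.417 | 9.4 | 44.9 |
| north-west | 0.833 | 12.6 | 21.9 |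
| north-west | 1.50 | 12.2 | 7.5 |
| north-west | 3.00 | 13.0 | 1.0 |
| north-west | 6.00 | 12.9 | 0 |
| west | 0.500 | 24.5 | 30.5 |
| west | 1.33 | 28.1 | 5.9 |
| west | 2.50 | 28.7 | 0.6 |
| west | 4.00 | 28.7 | 0.8 |
| west | 6.00 | 29.5 | 0.5 |
| north-east | 0.417 | 29.2 | 33.3 |
| north-east | 0.833 | 35.0 | 13.6 |
| north-east | 1.50 | 36.3 | 4.6 |
| north-east | 3.00 | 36.0 | 0.3 |
| north-east | 6.00 | 37.2 | 0 |

(readings scatter by 0.5 percentage points)

- the numbers in the tables scatter by 0.5 percentage points (one standard deviation)
- a reading or a percentage of target counts all its forms, free or not
- "hardly changes" means that all values lie within two and a half points (for a concentration: within two and a half percent of the largest)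

1. amount of target at the end, in percent of the substrate charged for beta, zeta, theta, in this order
2. the shape of the row from first to last (rises all the way / falls, then rises / hardly changes / rises, then falls / falls all the way)

In the west run substrate is down to 0.6 % at 2.50 min, with target at 28.7 %, and at 6.00 min target reads 29.5 %. So in the west run the end yield is a question of how the substrate divides, not of the clock. Dividing the rate that makes target by the rate that loses substrate elsewhere removes time and leaves odds: target made over substrate gone but not found as target. At the first readings these odds are 0.206 in the north-west run, 0.544 in the west run and 0.779 in the north-east run. Divided by each loading they give a mean of 3.50, which I call the early odds per equivalent of catalyst, a selectivity factor.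

Two extreme flasks can be solved in the head. In the first, free catalyst stays at its charge, the odds stay as they began, and the yield is odds over one plus odds: for theta that ceiling is 51.2 %. In the second, I suppose the catalyst dead once substrate stands where the north-east run had it at its first reading, with the rest of the substrate lost elsewhere, which gives theta 34.1 %, less than the ceiling. I expect theta to lie between them: in the north-east run, the readings show target taking 24.0 % of the substrate left after the first reading, less than the 43.8 % before it, but not zero.

The earlier runs end at 0.765, 0.822 and 0.856 of their ceilings, from the lowest loading to the highest. Zeta has a ceiling of 34.4 %. Carrying each fraction to its neighbour, I commit to 16.7 % for beta, 28.3 % for zeta and 43.8 % for theta.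

The forecast says 17 %, 27.9 % and 44 %, a row that rises all the way, with the caution “30 mol% is an extrapolation”.

    substrate + free catalyst → free catalyst + target (k = 2.30 M⁻¹ s⁻¹)
    substrate → side product (k = 0.0260 s⁻¹)
    free catalyst + target ⇌ idle complex (K = 470 M⁻¹, k = 0.890 M⁻¹ s⁻¹)
    free catalyst → spent catalyst A (k = 2.10 × 10⁻⁵ s⁻¹)
    free catalyst → spent catalyst B (k = 0.0180 s⁻¹)

Beta ends at 17.0 %, zeta at 27.8 % and theta at 44.1 %, so the row rises all the way. In theta at 8.00 min, spent catalyst B holds 73.6 % of the catalyst charged. The early odds per equivalent give theta its ceiling of 51.2 %, and the flask reaches 0.861 of it. For zeta the same odds give a ceiling of 34.4 %, and its 27.8 % is 0.808 of that.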